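Numbering used throughout (fixed by the steps below): 1 syringaldehyde; 2 its benzyl ether; 3 aryl formate (not isolated); 4 4-(benzyloxy)-3,5-dimethoxyphenol; 5 veratraldehyde; 6 geminal dichloride of 5; 7 bis-aryl acetal of 5 with 4; 8 1,1-diethoxyethene; 9 O-aryl oxocarbenium ion (not isolated); 10 tethered dialkoxycarbenium ion (not isolated); 11 (2S)-chroman 4,4-diethyl ketal; 12 (2S)-6-O-benzyl flavanone; 13 target.

## Analysis of the target

Compound 13 is a flavanone: benzene ring A is fused to a dihydropyranone ring C (O1, C2, C3, C4, C4a, C8a) that carries the 3,4-dimethoxyphenyl ring B at C2 and the ketone at C4. Ring A is oxygenated at every position except C8, with OMe at C5 and C7 and a free OH at C6, so the 6-oxygen must stay distinguishable from its two methylated neighbours throughout. C2 is the only stereocentre and the SMILES descriptor corresponds to S (O1 > C1' > C3 > H). This centre is benzylic, oxygen-bearing and β to the C4 carbonyl, so base, and more slowly strong acid, open ring C by retro-oxa-Michael reaction and racemise it; the C2–O1 bond is also a benzylic ether open to hydrogenolysis. Both aromatic rings are very electron-rich, which invites over-oxidation and stray Friedel–Crafts chemistry under acid. The difficulty is therefore not the skeleton but creating C2 in one absolute configuration by a step that is not the reversible closure of a chalcone, and then finishing without base. The strategy rests on reading C4a=C8a–O1–C2 as a cationic 2-oxadiene once C2 is an oxocarbenium carbon (ion 9), with C3–C4, at the ketal oxidation level, corresponding to ketene acetal 8. The ring A partner 4 is symmetric about its O–C1···C4 axis, so the two ortho carbons that could become C4a are equivalent.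

## Retrosynthetic reasoning

13 ⇒ 12. The O–CH2Ph bond on the 6-oxygen is cut last. A benzyl ether is chosen because this oxygen must survive peracid, carbonate base and a strong acid at low temperature, and must be freed without base, which would open ring C. Neutral hydrogenolysis should meet this.

12 ⇒ 11. The C4 carbonyl is traced back to the diethyl ketal. No complexity is gained; the ketal is simply the form in which the annulation delivers C4, and buffered aqueous acid should unmask it without touching C2.

11 ⇒ 7 + 8 (through 9 and 10). Ring C is opened at C2–C3 and C4–C4a. These two bonds separate a two-carbon piece at the acid oxidation level (8) from the four-atom unit C4a=C8a–O1–C2, which is a heterodiene when C2 is cationic (9).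
- The cut is preferred to the classical O1–C2 cut, whose forward reaction is a reversible oxa-Michael closure and a poor place to fix an enantiomer, and to a C4–C4a acylation cut, which leaves the stereocentre to be made separately.
- One step then forms both C–C bonds, ring C and the stereocentre, and delivers C4 at the ketone oxidation level.
- The forward reaction must ionise 7 under a chiral counter-anion, let 8 add to one face of 9, and close 10 onto the arene.
- A dialkyl ketene acetal is used rather than a silyl one, so that 10 has no silyl group to shed and cannot simply collapse to an ester.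
- The symmetrical acetal 7 is used rather than an unsymmetrical alkyl aryl acetal. In the latter the aryloxy group is the better leaving group and the alkoxy-stabilised cation the more stable one, so ionisation would be expected to go at least partly the wrong way. With two identical aryloxy groups either C–O cleavage gives 9, the acetal carbon is not a stereocentre, and the group lost is 4, which can be recovered.

7 ⇒ 4 + 6. Both acetal C–O bonds are cut, to two molecules of 4 and the geminal dichloride 6. Assembly by substitution under base is chosen over acid-mediated acetal exchange, because acid would let the very nucleophilic ring carbons of 4 attack the benzylic cation.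

6 ⇒ 5. The two C–Cl bonds are traced back to the aldehyde oxygen of 5, a one-step functional group change on a commodity aldehyde.

4 ⇒ 2 (through 3). The aryl C–O bond that becomes O1–C8a is traced back to the aryl–CHO bond of 2 by an aryl-migrating peracid oxidation. The three contiguous oxygens of ring A are thus bought in place, and the oxygen that becomes O1 is introduced at the one carbon that carried the formyl group.

2 ⇒ 1. The benzyl ether is cut back to the only free hydroxyl of 1, which is exactly the oxygen that ends as the 6-OH of 13.

## Alternatives that were turned down

Alternative 1: Ring A is disconnected at C4a–C5 and built last by an intramolecular Claisen (Dieckmann-type) condensation on a preformed, enantioenriched dihydropyranone. The precursor A2 carries a CH2–CO–CH(OBn)–CO2Et chain on the ring carbon that becomes C8a. Base forms the extended dienolate, the vinylogous α-carbon (future C4a) attacks the ester carbon (future C5), ethoxide leaves and enolisation gives the 5,7-dihydroxyflavanone A1.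
- For: it mirrors polyketide biosynthesis, and the C2 centre could come from an established catalytic asymmetric hetero-Diels–Alder reaction of 5. On the pedigree of its stereo-defining step it is stronger than the chosen route.
- Against: ring A is rebuilt although 1 supplies it ready-made. A2 needs a multistep assembly of a sensitive polycarbonyl chain. A1 then requires two O-methylations under base, one of them on the chelated 5-OH, on a flavanone that opens to the chalcone and racemises under exactly those conditions.
- Comparison: the chosen route differentiates the three ring A oxygens from the first step, uses no base after C2 is set and is roughly half as long.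

Alternative 2: Ring C is disconnected at C3=C4 by ring-closing metathesis. Second-generation Grubbs catalyst would join the internal vinyl carbon of the (S)-1-arylallyl aryl ether A4 to its silyl enol ether carbon, with extrusion of the two terminal CH2 groups, giving the cyclic silyl enol ether A3. Mild desilylation would lead to 12.
- For: every step has close precedent. The stereocentre can come from an asymmetric allylic etherification ([Ir(cod)Cl]2 with a chiral phosphoramidite). C4 arrives at the right oxidation level. On reliability of the individual steps this plan is stronger than the chosen one.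
- Against: the C–O bond of A4 is both allylic and electron-rich benzylic, so it can ionise, and the free C8 position allows aromatic Claisen rearrangement on warming with the ruthenium catalyst. The enol ether carbon is 1,1-disubstituted and flanked by two ortho substituents, so closure to a hindered trisubstituted enol ether should be slow and allyl ether isomerisation can compete. The phenol used in the etherification must already carry its ortho acyl group and is then a chelated, hindered nucleophile. The sequence runs to about ten steps.
- Comparison: the chosen route offers a single catalytic step that makes ring and stereocentre together, and a seven-step sequence in which the stereocentre never meets heat or a metal alkylidene.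

Alternative 3: Ring C is disconnected at O1–C2 and C3–C4 with an extra carbon on C3. A diarylprolinol silyl ether would convert the enal A6 into an iminium ion that takes the phenol oxygen of salicylaldehyde A7 at its β-carbon, and the enamine would condense with the aryl aldehyde to give the 2H-chromene-3-carbaldehyde A5.
- For: the domino is well precedented for salicylaldehydes and enals, is convergent, and builds ring C and the stereocentre from two simple aldehydes. On precedent of the key step it is stronger than the chosen route.
- Against: A5 has carbon where none is wanted and no oxygen where one is needed. The formyl group must be excised (for example with stoichiometric RhCl(PPh3)3) and C4 oxidised through a regioselective oxygenation of a hindered internal olefin (Wacker-type, PdCl2/CuCl/O2), adding at least three steps. 2-Aryl-2H-chromenes can also racemise by reversible electrocyclic ring opening, the formyl group of A7 is flanked by two ortho substituents, and the donor-rich A6 is a weak acceptor.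
- Comparison: the chosen annulation puts C4 at the ketone oxidation level directly, with nothing to remove.

Key step: step 5

Assumption: the sense of induction of the confined acid in step 5 cannot be predicted with confidence; the route is written with the catalyst enantiomer that delivers the (2S) series, to be assigned by a first screen.

## Steps

Step 1
Reactants: 1 syringaldehyde (4-hydroxy-3,5-dimethoxybenzaldehyde)
Product: 2 4-(benzyloxy)-3,5-dimethoxybenzaldehyde
Conditions: BnBr, K2CO3, DMF, 60 °C
Reagents that add atoms: benzyl bromide, BrCc1ccccc1
Why: Williamson etherification of the only acidic site; the benzyl ether marks the oxygen that becomes the 6-OH and tolerates the peracid, base and acid steps that follow.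

Step 2
Reactants: 2 4-(benzyloxy)-3,5-dimethoxybenzaldehyde
Product: 4 4-(benzyloxy)-3,5-dimethoxyphenol, via aryl formate 3 (not isolated)
Conditions: mCPBA, CH2Cl2, 0 °C → rt; aq. NaHCO3/Na2S2O3 wash; then K2CO3 (cat.), MeOH, rt
Reagents that add atoms: mCPBA, OOC(=O)c1cccc(Cl)c1
Why: Baeyer–Villiger (Dakin-type) oxidation; in this electron-rich aldehyde the aryl group migrates in the Criegee adduct to give formate 3, which mild methanolysis cleaves. A peracid is used because the alkaline Dakin reaction needs a free ortho or para hydroxyl.

Step 3
Reactants: 5 veratraldehyde (3,4-dimethoxybenzaldehyde)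
Product: 6 4-(dichloromethyl)-1,2-dimethoxybenzene
Conditions: SOCl2, DMF (cat.), CH2Cl2, 0 → 40 °C; evaporate, use crude
Reagents that add atoms: thionyl chloride, ClS(Cl)=O
Why: deoxygenative geminal dichlorination of an aromatic aldehyde through chloroiminium activation; the para methoxy group assists both C–Cl formations. The product is moisture-sensitive and should be used without purification.

Step 4
Reactants: 4 4-(benzyloxy)-3,5-dimethoxyphenol (2 equiv); 6 4-(dichloromethyl)-1,2-dimethoxybenzene
Product: 7 3,4-dimethoxybenzaldehyde bis[4-(benzyloxy)-3,5-dimethoxyphenyl] acetal
Conditions: Cs2CO3, MeCN, 4 Å MS, 0 °C → rt; purify on Et3N-deactivated silica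
Reagents that add atoms: none
Why: double nucleophilic substitution of a geminal dihalide by aryloxide (Williamson-type acetal synthesis); each chloride leaves with help from the para oxygen, and the caesium aryloxide in a dipolar aprotic solvent should attack through oxygen. Basic conditions avoid the Friedel–Crafts C-alkylation of the electron-rich phenol that acid would promote.

Step 5
Reactants: 7 3,4-dimethoxybenzaldehyde bis[4-(benzyloxy)-3,5-dimethoxyphenyl] acetal; 8 1,1-diethoxyethene
Product: 11 (2S)-6-(benzyloxy)-4,4-diethoxy-2-(3,4-dimethoxyphenyl)-5,7-dimethoxychroman, via oxocarbenium ion 9 (not isolated), via dialkoxycarbenium ion 10 (not isolated)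
Conditions: IDPi acid (5 mol%, the enantiomer that gives the (2S)-chroman; 1,1'-bi-2-naphthol-derived imidodiphosphorimidate, N-SO2CF3, 3,3'-bis[3,5-(CF3)2C6H3]), 8 (3 equiv), CH2Cl2/toluene, −78 → −40 °C; Et3N quench, cold dilute NaOH wash (recovers 4), basic alumina
Reagents that add atoms: none
Why: Proposed new method: the acid, directly or through the 1,1-diethoxyethyl cation it forms with 8, removes one aryloxy group of 7 as phenol 4 and leaves the planar ion 9 as a contact ion pair with the confined chiral anion; because both aryloxy groups are identical, no other cation can form. The CH2 carbon of 8 adds to C2 of 9 (Mukaiyama-type addition, C2–C3) to give 10, which has no silyl group to lose and should persist until the ortho carbon C4a, activated by O1 and 5-OMe (ortho) and 7-OMe (para), attacks it (C4–C4a); loss of the ring proton restores aromaticity and returns the acid. Overall this is a stepwise polar [4+2] annulation of the cationic 2-oxadiene C4a=C8a–O1=C2 with an electron-rich alkene; the closest known reactions are Lewis-acid-promoted oxa-Povarov reactions of aryl oxocarbenium ions with alkenes, which give racemic chromans, and chiral-acid-catalysed Mukaiyama-type additions of silyl ketene acetals to oxocarbenium ions, which stop at the ester. Ring C is closed by a 6-exo-trig intramolecular Friedel–Crafts alkylation (exo with respect to the C=O+ bond of 10, six-membered transition state). The C2 stereocentre is created in the first C–C bond formation and is controlled by the catalyst alone: the chiral anion must leave one face of 9 open to 8. The step needs 8 to outcompete liberated 4 for ion 9 (8 is by far the stronger carbon nucleophile and is in excess) and ring closure to outcompete capture of 10 at oxygen (an intramolecular, triply activated arene, low temperature and no added alcohol favour this); regioselectivity is secured by the two equivalent ortho positions of the aryl ether. Partial loss of ethanol from the crowded ketal to the enol ether would be harmless, since both are hydrolysed to the same ketone in step 6.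

Step 6
Reactants: 11 (2S)-6-(benzyloxy)-4,4-diethoxy-2-(3,4-dimethoxyphenyl)-5,7-dimethoxychroman
Product: 12 (2S)-6-(benzyloxy)-2-(3,4-dimethoxyphenyl)-5,7-dimethoxychroman-4-one
Conditions: PPTS (10 mol%), acetone/H2O 10:1, rt
Reagents that add atoms: water, O
Why: acid-catalysed ketal hydrolysis through the aryl-stabilised C4 oxocarbenium ion, which should be fast for a ketal on a trioxygenated ring, so a buffered acid at room temperature suffices. No base is present and the acid is too weak to open ring C, so C2 should be retained.

Step 7
Reactants: 12 (2S)-6-(benzyloxy)-2-(3,4-dimethoxyphenyl)-5,7-dimethoxychroman-4-one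
Product: 13 (2S)-2-(3,4-dimethoxyphenyl)-6-hydroxy-5,7-dimethoxychroman-4-one (CNP0313204.1)
Conditions: H2 (1 atm), 10% Pd/C, EtOAc, rt
Reagents that add atoms: none
Why: hydrogenolysis of an aryl benzyl ether under neutral conditions; O-benzyl cleavage should be faster than attack on the cyclic benzylic C2–O1 bond or the aryl ketone at ambient pressure. The neutral medium leaves C2 untouched.

## Compound list

1 | syringaldehyde (4-hydroxy-3,5-dimethoxybenzaldehyde) | COc1cc(C=O)cc(OC)c1O | starting material
2 | 4-(benzyloxy)-3,5-dimethoxybenzaldehyde | COc1cc(C=O)cc(OC)c1OCc1ccccc1 | intermediate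
3 | 4-(benzyloxy)-3,5-dimethoxyphenyl formate | COc1cc(OC=O)cc(OC)c1OCc1ccccc1 | intermediate (not isolated)
4 | 4-(benzyloxy)-3,5-dimethoxyphenol | COc1cc(O)cc(OC)c1OCc1ccccc1 | intermediate
5 | veratraldehyde (3,4-dimethoxybenzaldehyde) | COc1ccc(C=O)cc1OC | starting material
6 | 4-(dichloromethyl)-1,2-dimethoxybenzene | COc1ccc(C(Cl)Cl)cc1OC | intermediate
7 | 3,4-dimethoxybenzaldehyde bis[4-(benzyloxy)-3,5-dimethoxyphenyl] acetal; 5,5'-{[(3,4-dimethoxyphenyl)methylene]bis(oxy)}bis[2-(benzyloxy)-1,3-dimethoxybenzene] (achiral) | COc1ccc(C(Oc2cc(OC)c(OCc3ccccc3)c(OC)c2)Oc2cc(OC)c(OCc3ccccc3)c(OC)c2)cc1OC | intermediate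
8 | 1,1-diethoxyethene | C=C(OCC)OCC | starting material
9 | [4-(benzyloxy)-3,5-dimethoxyphenyl](3,4-dimethoxybenzylidene)oxonium, ion pair with the catalyst anion | COc1ccc(C=[O+]c2cc(OC)c(OCc3ccccc3)c(OC)c2)cc1OC | intermediate (not isolated)
10 | (3S)-3-[4-(benzyloxy)-3,5-dimethoxyphenoxy]-1,1-diethoxy-3-(3,4-dimethoxyphenyl)propan-1-ylium, ion pair with the catalyst anion | COc1ccc([C@H](CC(OCC)=[O+]CC)Oc2cc(OC)c(OCc3ccccc3)c(OC)c2)cc1OC | intermediate (not isolated)
11 | (2S)-6-(benzyloxy)-4,4-diethoxy-2-(3,4-dimethoxyphenyl)-5,7-dimethoxychroman | COc1ccc([C@@H]2CC(OCC)(OCC)c3c(cc(OC)c(OCc4ccccc4)c3OC)O2)cc1OC | intermediate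
12 | (2S)-6-(benzyloxy)-2-(3,4-dimethoxyphenyl)-5,7-dimethoxychroman-4-one | COc1ccc([C@@H]2CC(=O)c3c(cc(OC)c(OCc4ccccc4)c3OC)O2)cc1OC | intermediate
13 | (2S)-2-(3,4-dimethoxyphenyl)-6-hydroxy-5,7-dimethoxychroman-4-one (CNP0313204.1) | COc1ccc([C@@H]2CC(=O)c3c(cc(OC)c(O)c3OC)O2)cc1OC | target

## Step count and least certain steps

Total: 7 steps. Longest linear sequence: 6 steps (steps 1, 2, 4, 5, 6, 7); step 3 is a one-step branch.

Step 5 (key step, new method). Several things can go wrong.
- Most likely, the acid is drained by irreversible C-protonation of 8, followed by cationic oligomerisation of 8, before 7 is ionised.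
- Ion 10 may be captured at oxygen by liberated phenol or adventitious water, which leads to a ring-opened ester instead of ring closure.
- Facial discrimination may be weak if the large, flat, highly delocalised ion 9 pairs only loosely with the anion.
- Acid-mediated re-ionisation of the C2–O1 bond of 11 may erode the enantiomeric purity.

Fallback by known chemistry, setting out from 4 and returning at 12: Friedel–Crafts acetylation of 4 (Ac2O, BF3·OEt2) should give 1-[3-(benzyloxy)-6-hydroxy-2,4-dimethoxyphenyl]ethan-1-one F1. Condensation with N,N-dimethylformamide dimethyl acetal gives the enaminone (E)-1-[3-(benzyloxy)-6-hydroxy-2,4-dimethoxyphenyl]-3-(dimethylamino)prop-2-en-1-one F2, and acid-mediated ring closure gives 6-(benzyloxy)-5,7-dimethoxy-4H-chromen-4-one F3. Enantioselective conjugate addition of (3,4-dimethoxyphenyl)boronic acid F4 follows, with Pd(OCOCF3)2 and the enantiomer of 4-tert-butyl-2-(pyridin-2-yl)-4,5-dihydrooxazole that leads to 2S, NH4PF6 and water in ClCH2CH2Cl at 60 °C. This should deliver 12, from which steps 6 is skipped and step 7 follows.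

Step 4. The ambident, very electron-rich aryloxide may be alkylated at its ortho carbon instead of at oxygen by the benzylic cation, and 6 or 7 may hydrolyse with traces of water or on silica. Fallback, setting out from 5 and 4 and returning at 7 (it also bypasses step 3): 5 is converted with HC(OMe)3 and catalytic TsOH in MeOH into 4-(dimethoxymethyl)-1,2-dimethoxybenzene F5. This is exchanged with two equivalents of 4 under PPTS catalysis in toluene, with continuous removal of the alcohol over 5 Å sieves, to give 7.

Step 7. Hydrogenolysis may also cleave the benzylic C2–O1 bond, opening ring C, or reduce the aryl ketone, because ring B donates strongly into C2. Fallback, setting out from 12 and returning at 13: non-reductive debenzylation with BCl3 and pentamethylbenzene as cation scavenger in CH2Cl2 at −78 °C. The low temperature is meant to spare the 5-OMe group next to the carbonyl. This fallback makes no new compound (line F0).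

Step 6. Once the ketone is free, acid may promote reversible opening of ring C and partial loss of configuration at C2, or the crowded ketal may react sluggishly. Fallback, setting out from 11 and returning at 13, with the order of the last two operations reversed: hydrogenolysis of 11 (H2, 10% Pd/C, EtOAc with a trace of Et3N) should give (2S)-4,4-diethoxy-2-(3,4-dimethoxyphenyl)-5,7-dimethoxychroman-6-ol F6. Anhydrous ketal exchange with acetone (PPTS cat., rt) then releases 13 as the last operation, so the flavanone meets neither aqueous acid nor hydrogen.

## Further compounds

F1 | step 5 | 1-[3-(benzyloxy)-6-hydroxy-2,4-dimethoxyphenyl]ethan-1-one | CC(=O)c1c(O)cc(OC)c(OCc2ccccc2)c1OC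
F2 | step 5 | (E)-1-[3-(benzyloxy)-6-hydroxy-2,4-dimethoxyphenyl]-3-(dimethylamino)prop-2-en-1-one | CN(C)/C=C/C(=O)c1c(O)cc(OC)c(OCc2ccccc2)c1OC
F3 | step 5 | 6-(benzyloxy)-5,7-dimethoxy-4H-chromen-4-one | O=c1ccoc2cc(OC)c(OCc3ccccc3)c(OC)c12
F4 | step 5 | (3,4-dimethoxyphenyl)boronic acid (purchased reagent) | COc1ccc(B(O)O)cc1OC
F5 | step 4 | 4-(dimethoxymethyl)-1,2-dimethoxybenzene | COC(OC)c1ccc(OC)c(OC)c1
F0 | step 7 | none | none
F6 | step 6 | (2S)-4,4-diethoxy-2-(3,4-dimethoxyphenyl)-5,7-dimethoxychroman-6-ol | COc1ccc([C@@H]2CC(OCC)(OCC)c3c(cc(OC)c(O)c3OC)O2)cc1OC
A1 | alternative 1 | (2S)-6-(benzyloxy)-2-(3,4-dimethoxyphenyl)-5,7-dihydroxychroman-4-one | COc1ccc([C@@H]2CC(=O)c3c(cc(O)c(OCc4ccccc4)c3O)O2)cc1OC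
A2 | alternative 1 | ethyl 2-(benzyloxy)-4-[(2S)-2-(3,4-dimethoxyphenyl)-4-oxo-3,4-dihydro-2H-pyran-6-yl]-3-oxobutanoate | CCOC(=O)C(OCc1ccccc1)C(=O)CC1=CC(=O)C[C@@H](c2ccc(OC)c(OC)c2)O1
A3 | alternative 2 | (2S)-6-(benzyloxy)-4-[(tert-butyldimethylsilyl)oxy]-2-(3,4-dimethoxyphenyl)-5,7-dimethoxy-2H-chromene | COc1ccc([C@@H]2C=C(O[Si](C)(C)C(C)(C)C)c3c(cc(OC)c(OCc4ccccc4)c3OC)O2)cc1OC
A4 | alternative 2 | 2-(benzyloxy)-4-{1-[(tert-butyldimethylsilyl)oxy]vinyl}-5-{[(1S)-1-(3,4-dimethoxyphenyl)prop-2-en-1-yl]oxy}-1,3-dimethoxybenzene | C=C[C@H](Oc1cc(OC)c(OCc2ccccc2)c(OC)c1C(=C)O[Si](C)(C)C(C)(C)C)c1ccc(OC)c(OC)c1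
A5 | alternative 3 | (2R)-6-(benzyloxy)-2-(3,4-dimethoxyphenyl)-5,7-dimethoxy-2H-chromene-3-carbaldehyde | COc1ccc([C@@H]2C(C=O)=Cc3c(cc(OC)c(OCc4ccccc4)c3OC)O2)cc1OC
A6 | alternative 3 | (E)-3-(3,4-dimethoxyphenyl)prop-2-enal | COc1ccc(/C=C/C=O)cc1OC
A7 | alternative 3 | 3-(benzyloxy)-6-hydroxy-2,4-dimethoxybenzaldehyde | COc1cc(O)c(C=O)c(OC)c1OCc1ccccc1
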